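**Strategy.** Everything rests on cutting two bonds at the γ-lactone (ring O–C6–C7–C11–C12): C7–C8 and C11–C13. C7 is the branch point of the target, bonded to C6, C8 and C11, with the C6 and C7 substituents trans and C11 bearing the exocyclic methylene C13. This is the pattern left by 1,4-addition to a C6-substituted butenolide followed by enolate capture. In one flask the C8-lithiated dithiane from 5 (C1, C8–C10, C14), butenolide 19 (C3–C7, C11, C12, C15) and Eschenmoser's salt should give lactone 23 with C7 and C11 set. The ten-membered carbocycle (C1–C2) and the furanone (O–C3) are closed afterwards.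

Key step: step 11

Numbering used throughout: C1 ketone carbon, C2=C3 furanone alkene (C3 bears the ring oxygen), C4 (bears C15H2OH), C5H2, C6 (lactone O–CH), C7, C8 (O-angelate), C9H2, C10 (quaternary, C14 methyl, furanone oxygen), C11=C13H2, C12 lactone carbonyl.

Assumption: (S,S)-ProPhenol is taken to deliver the alkynylzinc to the Si face of aldehyde 15 (giving 6R); if the opposite sense is found, the enantiomeric ligand is used.

Remark: the spatial arrangement at C4, C6, C7 and C10 in 5, 19 and 23 is that of the target; descriptors at C4 change along the route only because CIP priorities change, and no centre is inverted.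

**Dithiane fragment**

Step 1
Reactants: 1 1,3-dithiane; 2 (R)-2-methylglycidol
Product: 4 (2S)-3-(1,3-dithian-2-yl)-2-methylpropane-1,2-diol, via 2-lithio-1,3-dithiane 3 (not isolated)
Conditions: n-BuLi (2.2 equiv), THF, −30 °C; then 2, DMPU, −30 °C → rt; H2O
Reagents that add atoms: none
Why: Corey–Seebach epoxide opening: the first equivalent of 3 forms the lithium alkoxide of 2 and the second attacks the unsubstituted oxirane CH2 (SN2), so the quaternary carbon (future C10) is untouched and keeps the configuration of 2; Payne rearrangement of this alkoxide is degenerate and cannot erode it.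

Step 2
Reactants: 4 (2S)-3-(1,3-dithian-2-yl)-2-methylpropane-1,2-diol
Product: 5 2-{[(4S)-2,2,4-trimethyl-1,3-dioxolan-4-yl]methyl}-1,3-dithiane
Conditions: 2,2-dimethoxypropane, PPTS (cat.), CH2Cl2, rt
Reagents that add atoms: 2,2-dimethoxypropane COC(C)(C)OC
Why: Acid-catalysed transketalisation should close the five-membered isopropylidene ketal on the 1,2-diol and leave the dithiane untouched.

**Butenolide fragment**

Step 3
Reactants: 6 (R)-4-benzyl-1,3-oxazolidin-2-one; 7 pent-4-enoyl chloride
Product: 8 (R)-4-benzyl-3-(pent-4-enoyl)-1,3-oxazolidin-2-one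
Conditions: Et3N, DMAP (cat.), CH2Cl2, 0 °C → rt
Reagents that add atoms: none
Why: N-Acylation of the Evans oxazolidinone by the acid chloride under DMAP catalysis.

Step 4
Reactants: 8 (R)-4-benzyl-3-(pent-4-enoyl)-1,3-oxazolidin-2-one
Product: 10 (R)-4-benzyl-3-[(2S)-2-(hydroxymethyl)pent-4-enoyl]-1,3-oxazolidin-2-one, via chlorotitanium enolate 9 (not isolated)
Conditions: TiCl4, iPr2NEt, CH2Cl2, 0 °C; then 1,3,5-trioxane, TiCl4, 0 °C; aq. NH4Cl
Reagents that add atoms: 1,3,5-trioxane C1OCOCO1
Why: Evans titanium-enolate aldol with formaldehyde (from trioxane/TiCl4): the chelated Z-enolate 9 is attacked on the face opposite the benzyl group, which sets the future C4 (2S in 10) with the new hydroxymethyl group as C15.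

Step 5
Reactants: 10 (R)-4-benzyl-3-[(2S)-2-(hydroxymethyl)pent-4-enoyl]-1,3-oxazolidin-2-one
Product: 11 (R)-4-benzyl-3-[(2S)-2-{[(tert-butyldiphenylsilyl)oxy]methyl}pent-4-enoyl]-1,3-oxazolidin-2-one
Conditions: TBDPSCl, imidazole, DMF, rt
Reagents that add atoms: tert-butyl(chloro)diphenylsilane CC(C)(C)[Si](Cl)(c1ccccc1)c1ccccc1
Why: Silylation of the primary alcohol; TBDPS is chosen for C15–O because it must outlast the HF·pyridine cleavage of the C3 TBS ether (step 12) and the aqueous acid of step 19.

Step 6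
Reactants: 11 (R)-4-benzyl-3-[(2S)-2-{[(tert-butyldiphenylsilyl)oxy]methyl}pent-4-enoyl]-1,3-oxazolidin-2-one
Product: 12 (2R)-2-{[(tert-butyldiphenylsilyl)oxy]methyl}pent-4-en-1-ol
Conditions: LiBH4, MeOH (1 equiv), THF, 0 °C
Reagents that add atoms: none
Why: Reductive cleavage of the N-acyl oxazolidinone by LiBH4 at the exocyclic carbonyl should give the C3 carbinol without touching the stereocentre and return the auxiliary.

Step 7
Reactants: 12 (2R)-2-{[(tert-butyldiphenylsilyl)oxy]methyl}pent-4-en-1-ol
Product: 13 (2R)-1-[(tert-butyldimethylsilyl)oxy]-2-{[(tert-butyldiphenylsilyl)oxy]methyl}pent-4-ene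
Conditions: TBSCl, imidazole, CH2Cl2, rt
Reagents that add atoms: tert-butyl(chloro)dimethylsilane CC(C)(C)[Si](C)(C)Cl
Why: Silylation; a TBS ether (not an oxidatively cleaved benzyl-type ether) is used on C3–O so that its removal after step 11 spares the dithiane and the tertiary amine.

Step 8
Reactants: 13 (2R)-1-[(tert-butyldimethylsilyl)oxy]-2-{[(tert-butyldiphenylsilyl)oxy]methyl}pent-4-ene
Product: 15 (3R)-4-[(tert-butyldimethylsilyl)oxy]-3-{[(tert-butyldiphenylsilyl)oxy]methyl}butanal, via ozonide 14 (not isolated)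
Conditions: O3, CH2Cl2, −78 °C; then PPh3, −78 °C → rt
Reagents that add atoms: ozone [O-][O+]=O
Why: Ozonolysis (Criegee) of the terminal alkene with reductive work-up should give the C6 aldehyde; the silyl ethers and the C4 centre (β to the aldehyde) are unaffected.

Step 9
Reactants: 15 (3R)-4-[(tert-butyldimethylsilyl)oxy]-3-{[(tert-butyldiphenylsilyl)oxy]methyl}butanal; 16 methyl propiolate
Product: 17 methyl (4R,6R)-7-[(tert-butyldimethylsilyl)oxy]-6-{[(tert-butyldiphenylsilyl)oxy]methyl}-4-hydroxyhept-2-ynoate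
Conditions: (S,S)-ProPhenol (20 mol %), Me2Zn, Ph3PO (40 mol %), toluene, 4 °C; aq. NH4Cl
Reagents that add atoms: none
Why: Catalytic asymmetric alkynylation (dinuclear zinc–ProPhenol): the zinc alkynylide of 16 is delivered to one aldehyde face under ligand control, which sets C6 (4R in 17) independently of the remote C4 centre.

Step 10
Reactants: 17 methyl (4R,6R)-7-[(tert-butyldimethylsilyl)oxy]-6-{[(tert-butyldiphenylsilyl)oxy]methyl}-4-hydroxyhept-2-ynoate
Product: 19 (5R)-5-[(2R)-3-[(tert-butyldimethylsilyl)oxy]-2-{[(tert-butyldiphenylsilyl)oxy]methyl}propyl]furan-2(5H)-one, via Z-hydroxy enoate 18 (not isolated)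
Conditions: H2 (1 atm), Lindlar catalyst, quinoline, EtOAc, rt; then PPTS (cat.), CH2Cl2, rt
Reagents that add atoms: none
Why: Lindlar cis-semihydrogenation gives the Z-γ-hydroxy enoate, which should lactonise (acid-catalysed transesterification) to the butenolide; C6 is not involved.

**Key step and completion**

Step 11
Reactants: 5 2-{[(4S)-2,2,4-trimethyl-1,3-dioxolan-4-yl]methyl}-1,3-dithiane; 19 (5R)-butenolide; 20 Eschenmoser's salt
Product: 23 (3R,4S,5R)-3-[(dimethylamino)methyl]-4-(2-{[(4S)-2,2,4-trimethyl-1,3-dioxolan-4-yl]methyl}-1,3-dithian-2-yl)-5-[(2R)-3-[(tert-butyldimethylsilyl)oxy]-2-{[(tert-butyldiphenylsilyl)oxy]methyl}propyl]oxolan-2-one, via lithiated dithiane 21 (not isolated), via lactone enolate 22 (not isolated)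
Conditions: 5, t-BuLi, THF/HMPA (9:1), −78 °C; then 19, −78 °C; then 20, −78 → 0 °C; aq. NaHCO3
Reagents that add atoms: none
Why: t-BuLi deprotonates the 2-alkyl dithiane at C8, the HMPA-separated lithiodithiane 21 adds in Michael fashion to C7 of butenolide 19 instead of attacking the lactone carbonyl, and the lithium enolate 22 then attacks the iminium carbon of 20 (Mannich reaction) to form C11–C13. The closest known reaction type is the tandem conjugate addition of 2-lithio-1,3-dithianes to butenolides with in situ enolate trapping, combined with the capture of lactone enolates by Eschenmoser's salt. No ring is closed; two skeletal bonds and two stereocentres are formed. C7 is set by approach of the bulky nucleophile anti to the C5 side chain on C6, the only substituent on the flat butenolide, which gives the C6/C7 trans lactone of the target. C11 is set by approach of the iminium ion anti to the new dithianyl group on C7, and its configuration is irrelevant because C11 becomes sp2 in step 22. The step needs 1,4- over 1,2-selectivity, secured by the soft sulfur-stabilised anion in THF/HMPA, and an anion that does not fragment, secured because the C10 oxygen is γ to C8 and no β-leaving group is present.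

Step 12
Reactants: 23 trans,trans-lactone with C8 dithiane and C13 amine
Product: 24 C3 alcohol (23 with the C3 TBS ether cleaved; all stereocentres as in 23)
Conditions: HF·pyridine, pyridine, THF, 0 °C → rt
Reagents that add atoms: none
Why: Selective desilylation: under buffered HF·pyridine the primary TBS ether is cleaved far faster than the primary TBDPS ether, and ketal, dithiane and lactone are inert.

Step 13
Reactants: 24 C3 alcohol
Product: 25 C3 aldehyde (stereocentres as in 23)
Conditions: SO3·pyridine, DMSO, iPr2NEt, CH2Cl2, 0 °C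
Reagents that add atoms: none
Why: Parikh–Doering oxidation should give the C3 aldehyde under conditions that tolerate the dithiane and the amine and are mild enough to keep the α-centre C4.

Step 14
Reactants: 25 C3 aldehyde
Product: 26 terminal alkyne C3≡C2H (stereocentres as in 23)
Conditions: dimethyl (1-diazo-2-oxopropyl)phosphonate, K2CO3, MeOH, 0 °C → rt
Reagents that add atoms: dimethyl (1-diazo-2-oxopropyl)phosphonate CC(=O)C(=[N+]=[N-])P(=O)(OC)OC
Why: Seyferth–Gilbert homologation with the Ohira–Bestmann reagent: the diazophosphonate anion adds to the aldehyde and the derived alkylidene carbene rearranges to the alkyne; it is run before C8 carries an ester, so that methanolic carbonate meets no acyl group that could migrate or be cleaved.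

Step 15
Reactants: 26 terminal alkyne
Product: 27 C8 ketone (dithiane replaced by C=O; other centres as in 23)
Conditions: PhI(OCOCF3)2, TFA (1.5 equiv), MeCN/H2O (9:1), 0 °C
Reagents that add atoms: water O
Why: Oxidative dethioketalisation with an iodine(III) reagent (Stork–Zhao): sulfur is oxidised and the sulfonium ion hydrolysed to the ketone, while TFA keeps the amine protonated and the short reaction at 0 °C should spare alkyne, ketal and TBDPS ether.

Step 16
Reactants: 27 C8 ketone
Product: 28 (8R)-alcohol (other centres as in 23)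
Conditions: (S)-Me-CBS (1.0 equiv), catecholborane (3 equiv), toluene, −78 → −40 °C; then MeOH, aq. NaHCO3
Reagents that add atoms: none
Why: Corey–Bakshi–Shibata reduction: the ketone binds anti to the α-branched C7 flank and the (S)-catalyst delivers hydride to give 8R (same sense as acetophenone to (R)-1-phenylethanol); reagent control is used because the ketone sits between two ring hydrogens of the trans,trans-lactone and has little intrinsic bias.

Step 17
Reactants: 28 (8R)-alcohol
Product: 29 iodoalkyne C3≡C2–I (stereocentres as in 28)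
Conditions: I2, morpholine, toluene, rt → 40 °C
Reagents that add atoms: iodine II
Why: Iodination of the terminal alkyne by the morpholine–iodine complex, a reagent compatible with the amine, the lactone and the free alcohol.

Step 18
Reactants: 29 iodoalkyne alcohol; 30 angelic acid
Product: 32 C8 angelate (stereocentres as in 28), via mixed anhydride 31 (not isolated)
Conditions: 30, 2,4,6-trichlorobenzoyl chloride, Et3N, toluene, rt; then 29, 80 °C
Reagents that add atoms: none
Why: Yamaguchi esterification through the mixed anhydride without DMAP; the absence of a nucleophilic catalyst avoids conjugate addition–elimination and should keep the Z geometry, and C8 retains its configuration because only the O–H bond reacts.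

Step 19
Reactants: 32 C8 angelate
Product: 33 C1,C10-diol (stereocentres as in 28)
Conditions: AcOH/H2O (4:1), 40 °C
Reagents that add atoms: none
Why: Acid hydrolysis of the isopropylidene ketal frees the C1 and C10 hydroxyls; angelate, iodoalkyne, lactone and the acid-stable TBDPS ether should survive.

Step 20
Reactants: 33 C1,C10-diol
Product: 34 C1 aldehyde with free C10 tertiary alcohol (stereocentres as in 28)
Conditions: SO3·pyridine, DMSO, iPr2NEt, CH2Cl2, 0 °C
Reagents that add atoms: none
Why: Parikh–Doering oxidation converts only the primary C1 alcohol (the C10 alcohol is tertiary) into the α-hydroxy aldehyde, which is used at once.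

Step 21
Reactants: 34 iodoalkyne aldehyde
Product: 36 ten-membered propargylic alcohol (C1–C2 formed; C1 carbinol as a mixture; other centres as in 28), via alkynylchromium species 35 (not isolated)
Conditions: CrCl2 (8 equiv), NiCl2 (2 mol %), THF, rt, syringe-pump addition to 2 mM; H2O
Reagents that add atoms: none
Why: Nozaki–Hiyama–Kishi (Takai) alkynylation: Cr(II) with catalytic Ni inserts into the C(sp)–I bond and the alkynylchromium(III) adds chemoselectively to the aldehyde, forming C1–C2 and the ten-membered ring under high dilution; the C1 centre is not controlled and is removed by oxidation in step 23.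

Step 22
Reactants: 36 macrocyclic propargylic alcohol
Product: 38 α-methylene lactone (C11=C13), via trimethylammonium iodide 37 (not isolated)
Conditions: MeI, THF, rt; then aq. NaHCO3, EtOAc, rt
Reagents that add atoms: none
Why: N-Methylation followed by base-induced β-elimination of trimethylamine (E1cB, the standard release of an α-methylene lactone from its Mannich base); done now that C8 is esterified, so C7–H is no longer acidified and the alkene cannot migrate into the ring.

Step 23
Reactants: 38 α-methylene lactone diol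
Product: 39 macrocyclic α'-hydroxy ynone (C1=O, C2≡C3)
Conditions: IBX, DMSO, rt
Reagents that add atoms: none
Why: IBX oxidises the secondary propargylic alcohol to the ynone without cleaving the 1,2-diol and leaves the tertiary C10 alcohol.

Step 24
Reactants: 39 α'-hydroxy ynone
Product: 40 15-O-TBDPS ether of the target (furanone closed)
Conditions: Ph3PAuNTf2 (5 mol %), toluene, rt
Reagents that add atoms: none
Why: Gold(I)-catalysed 5-endo-dig cycloisomerisation of the α'-hydroxy ynone: the C10 hydroxyl adds to gold-activated C3 and protodeauration should give the 3(2H)-furanone, C10 keeping its configuration.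

Step 25
Reactants: 40 15-O-TBDPS ether
Product: 41 target CNP0108636.1
Conditions: HF·pyridine, pyridine, THF, 0 °C → rt
Reagents that add atoms: none
Why: Fluoride cleavage of the primary TBDPS ether under acidic, non-nucleophilic conditions that the α-methylene lactone, the angelate and the furanone should tolerate.

**Compound list**

1 | 1,3-dithiane | C1CSCSC1 | starting material
2 | (R)-2-methylglycidol, (2R)-(2-methyloxiran-2-yl)methanol | OC[C@]1(C)CO1 | starting material
3 | 2-lithio-1,3-dithiane | [Li]C1SCCCS1 | intermediate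
4 | (2S)-3-(1,3-dithian-2-yl)-2-methylpropane-1,2-diol | C1CSC(SC1)C[C@@](O)(C)CO | intermediate
5 | 2-{[(4S)-2,2,4-trimethyl-1,3-dioxolan-4-yl]methyl}-1,3-dithiane | C1CSC(SC1)C[C@@]2(C)COC(C)(C)O2 | intermediate
6 | (R)-4-benzyl-1,3-oxazolidin-2-one | O=C1N[C@H](Cc2ccccc2)CO1 | starting material
7 | pent-4-enoyl chloride | C=CCCC(=O)Cl | starting material
8 | (R)-4-benzyl-3-(pent-4-enoyl)-1,3-oxazolidin-2-one | C=CCCC(=O)N1[C@H](Cc2ccccc2)COC1=O | intermediate
9 | chlorotitanium (Z)-enolate of 8 | C=CC/C=C(\O[Ti](Cl)(Cl)Cl)N1[C@H](Cc2ccccc2)COC1=O | intermediate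
10 | (R)-4-benzyl-3-[(2S)-2-(hydroxymethyl)pent-4-enoyl]-1,3-oxazolidin-2-one | C=CC[C@@H](CO)C(=O)N1[C@H](Cc2ccccc2)COC1=O | intermediate
11 | (R)-4-benzyl-3-[(2S)-2-{[(tert-butyldiphenylsilyl)oxy]methyl}pent-4-enoyl]-1,3-oxazolidin-2-one | C=CC[C@@H](CO[Si](c1ccccc1)(c2ccccc2)C(C)(C)C)C(=O)N3[C@H](Cc4ccccc4)COC3=O | intermediate
12 | (2R)-2-{[(tert-butyldiphenylsilyl)oxy]methyl}pent-4-en-1-ol | C=CC[C@@H](CO[Si](c1ccccc1)(c2ccccc2)C(C)(C)C)CO | intermediate
13 | (2R)-1-[(tert-butyldimethylsilyl)oxy]-2-{[(tert-butyldiphenylsilyl)oxy]methyl}pent-4-ene | C=CC[C@@H](CO[Si](c1ccccc1)(c2ccccc2)C(C)(C)C)CO[Si](C)(C)C(C)(C)C | intermediate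
14 | ozonide of 13 (3-substituted 1,2,4-trioxolane, mixture at the ring carbon) | C1OC(OO1)C[C@@H](CO[Si](c2ccccc2)(c3ccccc3)C(C)(C)C)CO[Si](C)(C)C(C)(C)C | intermediate
15 | (3R)-4-[(tert-butyldimethylsilyl)oxy]-3-{[(tert-butyldiphenylsilyl)oxy]methyl}butanal | O=CC[C@@H](CO[Si](c1ccccc1)(c2ccccc2)C(C)(C)C)CO[Si](C)(C)C(C)(C)C | intermediate
16 | methyl propiolate | C#CC(=O)OC | starting material
17 | methyl (4R,6R)-7-[(tert-butyldimethylsilyl)oxy]-6-{[(tert-butyldiphenylsilyl)oxy]methyl}-4-hydroxyhept-2-ynoate | COC(=O)C#C[C@H](O)C[C@@H](CO[Si](c1ccccc1)(c2ccccc2)C(C)(C)C)CO[Si](C)(C)C(C)(C)C | intermediate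
18 | methyl (2Z,4R,6R)-7-[(tert-butyldimethylsilyl)oxy]-6-{[(tert-butyldiphenylsilyl)oxy]methyl}-4-hydroxyhept-2-enoate | COC(=O)/C=C\[C@H](O)C[C@@H](CO[Si](c1ccccc1)(c2ccccc2)C(C)(C)C)CO[Si](C)(C)C(C)(C)C | intermediate
19 | (5R)-5-[(2R)-3-[(tert-butyldimethylsilyl)oxy]-2-{[(tert-butyldiphenylsilyl)oxy]methyl}propyl]furan-2(5H)-one (C3–C7/C11–C12/C15 butenolide) | O=C1C=C[C@@H](C[C@@H](CO[Si](c2ccccc2)(c3ccccc3)C(C)(C)C)CO[Si](C)(C)C(C)(C)C)O1 | intermediate
20 | Eschenmoser's salt (N,N-dimethylmethyleneiminium iodide) | C=[N+](C)C.[I-] | starting material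
21 | 2-lithio derivative of 5 | [Li]C1(SCCCS1)C[C@@]2(C)COC(C)(C)O2 | intermediate
22 | lithium enolate of the conjugate adduct (C6/C7 trans) | [Li]OC1=C[C@H](C2(SCCCS2)C[C@@]3(C)COC(C)(C)O3)[C@@H](C[C@@H](CO[Si](c4ccccc4)(c5ccccc5)C(C)(C)C)CO[Si](C)(C)C(C)(C)C)O1 | intermediate
23 | (3R,4S,5R)-trans,trans-lactone with C8 dithiane, C13 dimethylamine, C3–OTBS, C15–OTBDPS and C1/C10 acetonide | CN(C)C[C@@H]1C(=O)O[C@H](C[C@@H](CO[Si](c2ccccc2)(c3ccccc3)C(C)(C)C)CO[Si](C)(C)C(C)(C)C)[C@H]1C4(SCCCS4)C[C@@]5(C)COC(C)(C)O5 | intermediate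
24 | 23 with free C3 hydroxyl | CN(C)C[C@@H]1C(=O)O[C@H](C[C@@H](CO[Si](c2ccccc2)(c3ccccc3)C(C)(C)C)CO)[C@H]1C4(SCCCS4)C[C@@]5(C)COC(C)(C)O5 | intermediate
25 | C3 aldehyde | CN(C)C[C@@H]1C(=O)O[C@H](C[C@@H](CO[Si](c2ccccc2)(c3ccccc3)C(C)(C)C)C=O)[C@H]1C4(SCCCS4)C[C@@]5(C)COC(C)(C)O5 | intermediate
26 | terminal alkyne (C3≡C2H) with C8 dithiane | CN(C)C[C@@H]1C(=O)O[C@H](C[C@@H](CO[Si](c2ccccc2)(c3ccccc3)C(C)(C)C)C#C)[C@H]1C4(SCCCS4)C[C@@]5(C)COC(C)(C)O5 | intermediate
27 | C8 ketone | CN(C)C[C@@H]1C(=O)O[C@H](C[C@@H](CO[Si](c2ccccc2)(c3ccccc3)C(C)(C)C)C#C)[C@H]1C(=O)C[C@@]4(C)COC(C)(C)O4 | intermediate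
28 | (8R)-alcohol | CN(C)C[C@@H]1C(=O)O[C@H](C[C@@H](CO[Si](c2ccccc2)(c3ccccc3)C(C)(C)C)C#C)[C@H]1[C@H](O)C[C@@]4(C)COC(C)(C)O4 | intermediate
29 | (8R)-alcohol with iodoalkyne | CN(C)C[C@@H]1C(=O)O[C@H](C[C@@H](CO[Si](c2ccccc2)(c3ccccc3)C(C)(C)C)C#CI)[C@H]1[C@H](O)C[C@@]4(C)COC(C)(C)O4 | intermediate
30 | angelic acid, (Z)-2-methylbut-2-enoic acid | C/C=C(C)\C(=O)O | starting material
31 | angelic 2,4,6-trichlorobenzoic anhydride | C/C=C(C)\C(=O)OC(=O)c1c(Cl)cc(Cl)cc1Cl | intermediate
32 | (8R)-angelate, iodoalkyne, acetonide | CN(C)C[C@@H]1C(=O)O[C@H](C[C@@H](CO[Si](c2ccccc2)(c3ccccc3)C(C)(C)C)C#CI)[C@H]1[C@H](OC(=O)/C(C)=C\C)C[C@@]4(C)COC(C)(C)O4 | intermediate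
33 | C1,C10-diol | CN(C)C[C@@H]1C(=O)O[C@H](C[C@@H](CO[Si](c2ccccc2)(c3ccccc3)C(C)(C)C)C#CI)[C@H]1[C@H](OC(=O)/C(C)=C\C)C[C@@](O)(C)CO | intermediate
34 | C1 aldehyde with C10 tertiary alcohol | CN(C)C[C@@H]1C(=O)O[C@H](C[C@@H](CO[Si](c2ccccc2)(c3ccccc3)C(C)(C)C)C#CI)[C@H]1[C@H](OC(=O)/C(C)=C\C)C[C@@](O)(C)C=O | intermediate
35 | alkynylchromium(III) dichloride derived from 34 | CN(C)C[C@@H]1C(=O)O[C@H](C[C@@H](CO[Si](c2ccccc2)(c3ccccc3)C(C)(C)C)C#C[Cr](Cl)Cl)[C@H]1[C@H](OC(=O)/C(C)=C\C)C[C@@](O)(C)C=O | intermediate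
36 | ten-membered propargylic alcohol (C1–OH mixture), amine retained | CN(C)C[C@@H]1C(=O)O[C@@H]2C[C@@H](CO[Si](c3ccccc3)(c4ccccc4)C(C)(C)C)C#CC(O)[C@@](C)(O)C[C@@H](OC(=O)/C(C)=C\C)[C@@H]12 | intermediate
37 | trimethylammonium iodide of 36 | C[N+](C)(C)C[C@@H]1C(=O)O[C@@H]2C[C@@H](CO[Si](c3ccccc3)(c4ccccc4)C(C)(C)C)C#CC(O)[C@@](C)(O)C[C@@H](OC(=O)/C(C)=C\C)[C@@H]12.[I-] | intermediate
38 | α-methylene lactone, macrocyclic propargylic diol | C=C1C(=O)O[C@@H]2C[C@@H](CO[Si](c3ccccc3)(c4ccccc4)C(C)(C)C)C#CC(O)[C@@](C)(O)C[C@@H](OC(=O)/C(C)=C\C)[C@@H]12 | intermediate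
39 | macrocyclic α'-hydroxy ynone | C=C1C(=O)O[C@@H]2C[C@@H](CO[Si](c3ccccc3)(c4ccccc4)C(C)(C)C)C#CC(=O)[C@@](C)(O)C[C@@H](OC(=O)/C(C)=C\C)[C@@H]12 | intermediate
40 | 15-O-TBDPS ether of the target | C=C1C(=O)O[C@@H]2C[C@@H](CO[Si](c3ccccc3)(c4ccccc4)C(C)(C)C)C5=CC(=O)[C@](C)(C[C@@H](OC(=O)/C(C)=C\C)[C@@H]12)O5 | intermediate
41 | CNP0108636.1 | C=C1C(=O)O[C@@H]2C[C@@H](CO)C3=CC(=O)[C@](C)(C[C@@H](OC(=O)/C(C)=C\C)[C@@H]12)O3 | target

**Totals.** 25 steps in all (steps 1–2 dithiane, 3–10 butenolide, 11 key step, 12–25 completion). Longest linear sequence: 23 steps (steps 3–25).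

**Steps most likely to fail**

Step 11 (key step). The hindered lithiodithiane may attack the lactone carbonyl or remove the C6 proton instead of adding to C7, and the HMPA-solvated enolate may exchange protons with unreacted butenolide or react sluggishly with the sparingly soluble iminium salt, so that aminomethylation stays incomplete. The fallback separates the two bond formations. It sets out from 5 and 19: the conjugate addition is run alone and quenched at −78 °C with acetic acid to give the C6/C7-trans lactone F1, which is isolated. F1 is then enolised with LDA in THF at −78 °C (no HMPA, no competing acceptor) and treated with 20, the classical two-operation α-aminomethylation of a lactone, and the route is rejoined at 23.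

Step 16 (C8 reduction). Hydride may be delivered to the wrong face of C8 if the neopentyl-type C9 flank competes with C7 as the larger group or if the C7 centre overrides the catalyst, giving mainly or partly the 8S carbinol. The fallback uses inversion instead of retention at the esterification. It sets out from 27: the 8S alcohol F2 is made deliberately with whichever catalyst enantiomer gives it cleanly and iodinated as in step 17 to F3. A Mitsunobu reaction of F3 with angelic acid 30 (PPh3, DIAD, toluene, 0 °C) then installs the angelate with inversion at C8 and without a nucleophilic acyl-transfer catalyst, and the route is rejoined at 32.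

Step 21 (macrocyclisation). Intermolecular coupling, oligomerisation or simple reduction of the iodoalkyne may outrun ring closure, because the forming ten-membered ring must accommodate the linear C4–C3≡C2–C1 unit. The fallback closes a less strained cis-cycloalkene and forms the furanone oxidatively. It sets out from 33: diimide (potassium azodicarboxylate, AcOH, pyridine/MeOH) reduces the iodoalkyne to the (Z)-iodoalkene F4, and Parikh–Doering oxidation gives aldehyde F5. Nozaki–Hiyama–Kishi alkenylation (CrCl2, cat. NiCl2, DMSO, high dilution) gives the (Z)-cyclodecenol F6. MeI then NaHCO3 gives the α-methylene lactone F7, and IBX gives the (Z)-α'-hydroxy enone F8. A Pd(II)-catalysed oxidative (Wacker-type) 5-endo cyclisation (PdCl2(MeCN)2, CuCl, O2, DME) then closes the furanone, and the route is rejoined at 40.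

**Further compounds**

F1 | step 11 | C6/C7-trans conjugate adduct without the C13 aminomethyl group | O=C1C[C@H](C2(SCCCS2)C[C@@]3(C)COC(C)(C)O3)[C@@H](C[C@@H](CO[Si](c4ccccc4)(c5ccccc5)C(C)(C)C)CO[Si](C)(C)C(C)(C)C)O1
F2 | step 16 | (8S)-alcohol, C8 epimer of 28 | CN(C)C[C@@H]1C(=O)O[C@H](C[C@@H](CO[Si](c2ccccc2)(c3ccccc3)C(C)(C)C)C#C)[C@H]1[C@@H](O)C[C@@]4(C)COC(C)(C)O4
F3 | step 16 | (8S)-alcohol with iodoalkyne, C8 epimer of 29 | CN(C)C[C@@H]1C(=O)O[C@H](C[C@@H](CO[Si](c2ccccc2)(c3ccccc3)C(C)(C)C)C#CI)[C@H]1[C@@H](O)C[C@@]4(C)COC(C)(C)O4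
F4 | step 21 | (Z)-iodoalkene C1,C10-diol | CN(C)C[C@@H]1C(=O)O[C@H](C[C@@H](CO[Si](c2ccccc2)(c3ccccc3)C(C)(C)C)/C=C\I)[C@H]1[C@H](OC(=O)/C(C)=C\C)C[C@@](O)(C)CO
F5 | step 21 | (Z)-iodoalkene C1 aldehyde | CN(C)C[C@@H]1C(=O)O[C@H](C[C@@H](CO[Si](c2ccccc2)(c3ccccc3)C(C)(C)C)/C=C\I)[C@H]1[C@H](OC(=O)/C(C)=C\C)C[C@@](O)(C)C=O
F6 | step 21 | ten-membered (Z)-allylic alcohol, amine retained | CN(C)C[C@@H]1C(=O)O[C@@H]2C[C@@H](CO[Si](c3ccccc3)(c4ccccc4)C(C)(C)C)/C=C\C(O)[C@@](C)(O)C[C@@H](OC(=O)/C(C)=C\C)[C@@H]12
F7 | step 21 | α-methylene lactone (Z)-allylic diol | C=C1C(=O)O[C@@H]2C[C@@H](CO[Si](c3ccccc3)(c4ccccc4)C(C)(C)C)/C=C\C(O)[C@@](C)(O)C[C@@H](OC(=O)/C(C)=C\C)[C@@H]12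
F8 | step 21 | macrocyclic (Z)-α'-hydroxy enone | C=C1C(=O)O[C@@H]2C[C@@H](CO[Si](c3ccccc3)(c4ccccc4)C(C)(C)C)/C=C\C(=O)[C@@](C)(O)C[C@@H](OC(=O)/C(C)=C\C)[C@@H]12
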